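**Plan**

Locants: carane numbering C-1 to C-7 and C-10 for the terpene part (C-3 is the O-bearing ring-fusion carbon, C-2 the ring-fusion CH next to the cyclopropane, C-4 the CHMe carbon); C-11 is the CH2 between C-10 and the methyl-bearing quaternary carbon C-2′; C-1′ is the benzylic CH(iBu).
Retrosynthesis: first the two CHO groups and the two phenolic OH (formylation, O-demethylation), then the isobutyl group (back to a C-1′ aryl ketone); then, in one cut, the aryl C–O(C-3) ether bond and the C-2′–C-2 bond; then C-2′–C-11, C-10–C-11 and C-4–CH3, back to (+)-3-carene and 1-fluoro-3,5-dimethoxybenzene.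
Forward: cyclopropane and six-membered ring come with (+)-3-carene; the chain is joined C-10–C-11, then C-11–C-2′; the cyclopentane (C-3, C-10, C-11, C-2′, C-2) and the bridging benzoxepine ring (ArC–O–C-3–C-2–C-2′–C-1′) close together in step 9; isobutyl, formyl groups and free phenols follow.
Enabling feature: the ether oxygen sits on C-3 directly beside the cyclopropylcarbinyl C-2, so a C-2/C-3 epoxide is a latent O–C–C 1,3-dipole whose alkoxide is unmasked only by the C–C bond formation. The aryl carbon to be etherified is ortho to C-1′, so a C-1′ carbonyl both acidifies C-2′ and activates an ortho C–F for SNAr; on the new cyclopentane the C-3 oxygen and the aroyl group are 1,3-cis.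
Stereochemistry: C-1/C-6 from (+)-3-carene; C-4 by anti opening of the α-epoxide; C-3 by bromonium/water anti addition (oxygen onto the cyclopropane face); C-2 and C-2′ in step 9 (SN2 inversion, aroyl group exo); C-1′ by exo attack on the benzylic cation.

Key step: step 9

Assumption: C-2′ in 13 and C-1′ in 17 are planarised in the following step, so both are drawn without descriptor; the enolate geometries of 12 and 14 are left open.

**Route**

Step 1
Reactants: 1 1-fluoro-3,5-dimethoxybenzene
Product: 2 1-(2-fluoro-4,6-dimethoxyphenyl)propan-1-one
Conditions: EtCOCl, AlCl3, CH2Cl2, 0 °C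
Reagents that add atoms: propionyl chloride, CCC(Cl)=O
Why: Friedel–Crafts acylation should occur at the position ortho to F and ortho/para to the two OMe groups, the site between the two OMe groups being the more hindered one.

Step 2
Reactants: 3 (+)-3-carene
Product: 4 3α,4α-epoxycarane (epoxide trans to the cyclopropane)
Conditions: mCPBA, NaHCO3, CH2Cl2, 0 °C
Reagents that add atoms: mCPBA, OOC(=O)c1cccc(Cl)c1
Why: Prilezhaev epoxidation should take place on the face anti to the gem-dimethylcyclopropane.

Step 3
Reactants: 4 3α,4α-epoxycarane
Product: 5 4-methylcaran-3-ol (3-OH trans, 4-CH3 cis to the cyclopropane)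
Conditions: MeMgCl, CuI (10 mol %), THF, −30 → 0 °C; aq. NH4Cl
Reagents that add atoms: methylmagnesium chloride, C[Mg]Cl
Why: Copper-catalysed Grignard opening of the trisubstituted epoxide should proceed by SN2 at the secondary C-4 anti to the oxygen (trans-diaxial), which places the new methyl group cis to the cyclopropane.

Step 4
Reactants: 5 4-methylcaran-3-ol
Product: 6 4-methylcar-2-ene (3,4,7,7-tetramethylbicyclo[4.1.0]hept-2-ene, 4-CH3 cis to the cyclopropane)
Conditions: SOCl2, pyridine, 0 °C
Reagents that add atoms: none
Why: E2-type dehydration through the chlorosulfite should remove the anti-periplanar H-2 (the anti position on C-4 carries the methyl group) and give the cyclopropane-conjugated alkene without touching a stereocentre.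

Step 5
Reactants: 6 4-methylcar-2-ene
Product: 8 2-(4,7,7-trimethylbicyclo[4.1.0]hept-2-en-3-yl)ethan-1-ol, via allylpotassium 7 (not isolated)
Conditions: n-BuLi, KOtBu, hexane, 0 °C → rt; then (CH2O)n, THF, −78 °C → rt
Reagents that add atoms: formaldehyde (from paraformaldehyde), C=O
Why: Schlosser-base allylic metalation should remove a proton from the C-10 methyl group (primary, least hindered allylic site), and the allylpotassium should add to formaldehyde at this unhindered terminus so that the ring double bond is kept.

Step 6
Reactants: 8 2-(4,7,7-trimethylbicyclo[4.1.0]hept-2-en-3-yl)ethan-1-ol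
Product: 9 3-(2-iodoethyl)-4,7,7-trimethylbicyclo[4.1.0]hept-2-ene
Conditions: PPh3, I2, imidazole, CH2Cl2, 0 °C
Reagents that add atoms: iodine, II
Why: Appel-type iodination (SN2 on the alkoxyphosphonium ion) converts the primary alcohol under buffered conditions that the vinylcyclopropane should tolerate.

Step 7
Reactants: 9 3-(2-iodoethyl)-4,7,7-trimethylbicyclo[4.1.0]hept-2-ene
Product: 11 2,3-epoxy-3-(2-iodoethyl)-4,7,7-trimethylbicyclo[4.1.0]heptane (epoxide oxygen cis to the cyclopropane), via bromohydrin 10 (not isolated)
Conditions: NBS, acetone/H2O, 0 °C; then K2CO3, MeOH, 0 °C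
Reagents that add atoms: water, O; N-bromosuccinimide, BrN1C(=O)CCC1=O (its Br is present only in 10)
Why: Bromonium formation on the face anti to both the cyclopropane and the C-4 methyl, Markovnikov anti attack of water at the tertiary C-3 and base-induced SN2 closure of the trans-bromohydrin should put the epoxide oxygen on the cyclopropane face, the face that direct peracid epoxidation does not reach.

Step 8
Reactants: 2 1-(2-fluoro-4,6-dimethoxyphenyl)propan-1-one; 11 epoxy iodide
Product: 13 1-(2-fluoro-4,6-dimethoxyphenyl)-2-methyl-4-(2,3-epoxy-4,7,7-trimethylbicyclo[4.1.0]hept-3-yl)butan-1-one (epoxy ketone), via lithium enolate 12 (not isolated)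
Conditions: LiHMDS, THF, −78 °C; then 11, DMPU, −78 → −20 °C
Reagents that add atoms: none
Why: SN2 C-alkylation of the ketone enolate by the primary iodide joins the fragments, and the new α-centre needs no control because it is enolised again in step 9.

Step 9
Reactants: 13 epoxy ketone
Product: 16 bridged tetracyclic aryl ketone (C-1′ = C=O, ring as its dimethyl ether), via potassium enolate 14 (not isolated), via potassium alkoxide 15 (not isolated)
Conditions: KHMDS (1.3 equiv), 18-crown-6, THF, −40 → 45 °C
Reagents that add atoms: none
Why: Proposed new method: KHMDS deprotonates C-2′ to the tetrasubstituted enolate 14, whose carbon opens the epoxide by SN2 at C-2 anti to the oxygen, and the C-3 potassium alkoxide 15 released in that act then displaces the ortho fluoride of the now non-enolisable aryl ketone by addition–elimination, so that the C-2′–C-2 and aryl C–O bonds form in one relay. The closest known reaction types are the intramolecular opening of epoxides by nitrile- or ketone-stabilised carbanions (Stork-type epoxide cyclisation), alkoxide SNAr on 2-fluoroaryl ketones and epoxide-opening/SNAr domino sequences; their union in this endo/bridging mode is without precedent. The cyclopentane closes in a 5-endo epoxide opening with the enolate C=C exocyclic to the new ring, and the oxepine ring closes by 7-exo attack of the alkoxide on the C–F carbon. C-2 is set by inversion at the epoxide, C-3 is carried over unchanged, and C-2′ is set by the enolate face, the bulky aroyl enolate unit lying exo to the six-membered ring and on the side of the epoxide oxygen (K+ bridging), which is also the only epimer able to close the ether ring. The step needs attack at C-2 and not 4-exo attack at C-3 or O-alkylation: C-3 is fully substituted and would give a cyclobutane with two adjacent quaternary carbons, whereas C-2 is secondary and its SN2 transition state is stabilised by the adjacent cyclopropane; a silazide base is used so that the arene C–H between F and OMe is not metalated.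

Step 10
Reactants: 16 bridged aryl ketone
Product: 17 bridged benzylic alcohol (C-1′ = CHOH)
Conditions: LiAlH4, THF, 0 °C
Reagents that add atoms: none
Why: Hydride reduction of the non-enolisable aryl ketone gives the benzylic alcohol, whose configuration is irrelevant because C-1′ is ionised in the next step.

Step 11
Reactants: 17 bridged benzylic alcohol
Product: 18 C-1′ 2-methylallyl compound (dimethyl ether)
Conditions: methallyltrimethylsilane, InCl3 (10 mol %), CH2Cl2, −20 °C
Reagents that add atoms: methallyltrimethylsilane, C=C(C)C[Si](C)(C)C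
Why: Lewis-acid ionisation gives the 2,4,6-trioxygenated benzylic cation, which the allylsilane (Hosomi–Sakurai-type SN1 allylation) should attack on the exo face of the bicyclo[4.2.1] core, syn to the one-carbon bridge C-2, so that H-1′ ends syn to the two-carbon bridge as in the target.

Step 12
Reactants: 18 2-methylallyl compound
Product: 19 isobutyl compound (target skeleton as its dimethyl ether, without CHO groups)
Conditions: H2 (1 atm), Pd/C, EtOAc, rt
Reagents that add atoms: none
Why: Catalytic hydrogenation of the 1,1-disubstituted alkene under mild conditions should leave the gem-dimethylcyclopropane and the aryl ethers intact.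

Step 13
Reactants: 19 isobutyl compound
Product: 20 diformyl dimethyl ether
Conditions: Cl2CHOMe, TiCl4, CH2Cl2, −78 → 0 °C; then H2O
Reagents that add atoms: dichloromethyl methyl ether, COC(Cl)Cl; water, O
Why: Rieche formylation should functionalise the only two free positions of the phloroglucinol triether ring, as is usual for making diformylphloroglucinol ethers.

Step 14
Reactants: 20 diformyl dimethyl ether
Product: 21 CNP0202714.1 (target)
Conditions: EtSNa, DMF, 100 °C; aq. HCl work-up
Reagents that add atoms: none
Why: Thiolate O-demethylation (SN2 at methyl, each aryloxide leaving group stabilised by ortho/para CHO) should free both phenols without acid, while the tertiary alkyl aryl ether cannot react by SN2.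

**Compound list**

1 | 1-fluoro-3,5-dimethoxybenzene | COc1cc(F)cc(OC)c1 | starting material
2 | 1-(2-fluoro-4,6-dimethoxyphenyl)propan-1-one | CCC(=O)c1c(F)cc(OC)cc1OC | intermediate
3 | (+)-3-carene, (1S,6R) | CC1=CC[C@@H]2[C@H](C1)C2(C)C | starting material
4 | 3α,4α-epoxycarane (epoxide trans to cyclopropane) | C[C@@]12O[C@@H]1C[C@@H]1[C@H](C2)C1(C)C | intermediate
5 | 4-methylcaran-3-ol (3-OH trans, 4-CH3 cis to cyclopropane) | C[C@@]1(O)[C@@H](C)C[C@@H]2[C@H](C1)C2(C)C | intermediate
6 | 4-methylcar-2-ene (4-CH3 cis to cyclopropane) | CC1=C[C@H]2[C@@H](C[C@@H]1C)C2(C)C | intermediate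
7 | allylpotassium of 6 (C-10 metalated) | [K+].[CH2-]C1=C[C@H]2[C@@H](C[C@@H]1C)C2(C)C | intermediate
8 | 2-(4,7,7-trimethylbicyclo[4.1.0]hept-2-en-3-yl)ethan-1-ol | OCCC1=C[C@H]2[C@@H](C[C@@H]1C)C2(C)C | intermediate
9 | 3-(2-iodoethyl)-4,7,7-trimethylbicyclo[4.1.0]hept-2-ene | ICCC1=C[C@H]2[C@@H](C[C@@H]1C)C2(C)C | intermediate
10 | bromohydrin: 2-bromo-3-(2-iodoethyl)-4,7,7-trimethylbicyclo[4.1.0]heptan-3-ol (Br trans, OH cis to cyclopropane) | ICC[C@@]1(O)[C@@H](Br)[C@H]2[C@@H](C[C@@H]1C)C2(C)C | intermediate
11 | epoxy iodide: 2,3-epoxy-3-(2-iodoethyl)-4,7,7-trimethylbicyclo[4.1.0]heptane (oxygen cis to cyclopropane) | ICC[C@@]12O[C@@H]1[C@H]1[C@@H](C[C@@H]2C)C1(C)C | intermediate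
12 | lithium enolate of 2 | [Li+].CC=C([O-])c1c(F)cc(OC)cc1OC | intermediate
13 | epoxy ketone (C-2′ epimers) | CC(CC[C@@]12O[C@@H]1[C@H]1[C@@H](C[C@@H]2C)C1(C)C)C(=O)c1c(F)cc(OC)cc1OC | intermediate
14 | potassium enolate of 13 | [K+].CC(CC[C@@]12O[C@@H]1[C@H]1[C@@H](C[C@@H]2C)C1(C)C)=C([O-])c1c(F)cc(OC)cc1OC | intermediate
15 | potassium alkoxide: cis-fused cyclopentane closed, C-3 O–, aroyl cis to O, aryl fluoride intact | [K+].[O-][C@]12CC[C@](C)(C(=O)c3c(F)cc(OC)cc3OC)[C@H]1[C@H]1[C@@H](C[C@@H]2C)C1(C)C | intermediate
16 | bridged tetracyclic aryl ketone (C-1′ = C=O, dimethyl ether) | O=C1c2c(OC)cc(OC)cc2O[C@]23CC[C@@]1(C)[C@H]2[C@H]1[C@@H](C[C@@H]3C)C1(C)C | intermediate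
17 | bridged benzylic alcohol (C-1′ epimers) | OC1c2c(OC)cc(OC)cc2O[C@]23CC[C@@]1(C)[C@H]2[C@H]1[C@@H](C[C@@H]3C)C1(C)C | intermediate
18 | C-1′ 2-methylallyl compound (dimethyl ether) | C=C(C)C[C@H]1c2c(OC)cc(OC)cc2O[C@]23CC[C@@]1(C)[C@H]2[C@H]1[C@@H](C[C@@H]3C)C1(C)C | intermediate
19 | isobutyl compound (dimethyl ether, no CHO) | CC(C)C[C@H]1c2c(OC)cc(OC)cc2O[C@]23CC[C@@]1(C)[C@H]2[C@H]1[C@@H](C[C@@H]3C)C1(C)C | intermediate
20 | diformyl dimethyl ether | CC(C)C[C@H]1c2c(OC)c(C=O)c(OC)c(C=O)c2O[C@]23CC[C@@]1(C)[C@H]2[C@H]1[C@@H](C[C@@H]3C)C1(C)C | intermediate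
21 | CNP0202714.1 | CC(C)C[C@H]1c2c(O)c(C=O)c(O)c(C=O)c2O[C@]23CC[C@@]1(C)[C@H]2[C@H]1[C@@H](C[C@@H]3C)C1(C)C | target

**Step count and risks**

Total step count: 14. Longest linear sequence: 13 steps (steps 2–14, from (+)-3-carene); step 1 is convergent.

Steps most likely to fail:

Step 9 (proposed new method). The enolate carbon may attack the fully substituted epoxide carbon (4-exo mode) or the enolate may O-alkylate instead of undergoing the 5-endo C-alkylation, or ring closure may place the aroyl group on the face of C-2′ from which the alkoxide cannot reach the arene. The fallback separates the two bond formations and makes the C–C bond under Lewis-acid rather than anionic control, using known reaction types. It sets out from 13: TMSOTf/Et3N should give the trimethylsilyl enol ether F1. Et2AlCl (or TiCl4), CH2Cl2, −78 °C should then effect an intramolecular Mukaiyama-type opening of the activated epoxide at the cyclopropyl-stabilised C-2, giving after work-up the hydroxy ketone F2. KH in THF/DMF then closes the aryl ether by alkoxide SNAr on the 2-fluoroaryl ketone, and the route is rejoined at 16.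

Step 7. The bromonium ion may open with participation of the cyclopropane (homoallylic ring opening) or in the anti-Markovnikov sense, and the labile cyclopropyl epoxide may be lost on isolation. The fallback goes through the less cationic seleniranium ion. It sets out from 9: PhSeCl in MeCN/H2O (hydroxyselenation, same anti/Markovnikov sense) should give the β-hydroxy selenide F3. Se-methylation with Me3OBF4 gives the selenonium salt F4, and KOH induces intramolecular displacement of the selenide with inversion at C-2, which returns to 11.

Step 11. The allylsilane may attack the other face of the benzylic cation (wrong C-1′ epimer), or the cation may fragment by ionisation of the C-3–O bond. The fallback reverses the order in which carbon and hydrogen are brought to C-1′, so that the same facial preference gives the opposite configuration and the carbon group is introduced without a cation. It sets out from 16: methallylmagnesium chloride/CeCl3 should give the tertiary alcohol F5. H2, Pd/C gives the isobutyl carbinol F6, and ionic deoxygenation (Et3SiH, BF3·OEt2, CH2Cl2, −78 °C) delivers hydride to the benzylic cation and rejoins the route at 19.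

Further compounds
F1 | step 9 | trimethylsilyl enol ether of 13 | CC(CC[C@@]12O[C@@H]1[C@H]1[C@@H](C[C@@H]2C)C1(C)C)=C(O[Si](C)(C)C)c1c(F)cc(OC)cc1OC
F2 | step 9 | hydroxy ketone (neutral form of 15) | O[C@]12CC[C@](C)(C(=O)c3c(F)cc(OC)cc3OC)[C@H]1[C@H]1[C@@H](C[C@@H]2C)C1(C)C
F3 | step 7 | β-hydroxy selenide (PhSe trans, OH cis to cyclopropane) | ICC[C@@]1(O)[C@@H]([Se]c3ccccc3)[C@H]2[C@@H](C[C@@H]1C)C2(C)C
F4 | step 7 | methyl(phenyl)selenonium tetrafluoroborate of F3 | ICC[C@@]1(O)[C@@H]([Se+](C)c3ccccc3)[C@H]2[C@@H](C[C@@H]1C)C2(C)C.F[B-](F)(F)F
F5 | step 11 | C-1′ tertiary alcohol with 2-methylallyl group | C=C(C)CC1(O)c2c(OC)cc(OC)cc2O[C@]23CC[C@@]1(C)[C@H]2[C@H]1[C@@H](C[C@@H]3C)C1(C)C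
F6 | step 11 | C-1′ tertiary alcohol with isobutyl group | CC(C)CC1(O)c2c(OC)cc(OC)cc2O[C@]23CC[C@@]1(C)[C@H]2[C@H]1[C@@H](C[C@@H]3C)C1(C)C
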